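**Retrosynthetic overview**

1. The target comes from global hydrogenolysis of a benzyl/diphenylmethylene-protected 3'-O-(tri-O-benzylgalloyl)gallocatechin. That ester is made by chemoselective acylation of the 3'-phenol, after pivalate and allyl removal from the annulation product.
2. Key disconnection: ring C (O1–C2–C3–C4–C4a–C8a) is cut at O1–C2 and C3–C4. Ring A supplies O1–C8a–C4a–C4 as an o-quinone methide. C2–C3 comes from an (E)-aryl enol pivalate, whose E geometry becomes the trans H2/H3 relationship of the (2R,3S) product.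
3. Dienophile: copper-catalysed C–O coupling of an (E)-styryltrifluoroborate with pivalic acid, preceded by boron-Wittig olefination of a ring-B aldehyde made from 3,4,5-trihydroxybenzaldehyde. O4'/O5' are tied as a diphenylmethylene ketal so that the para oxygen stays conjugated with ring B; O3' is an allyl ether.
4. Quinone methide precursor: 3,5-bis(benzyloxy)-2-(hydroxymethyl)phenol, from 2,4,6-trihydroxybenzaldehyde by dibenzylation and reduction.
5. Ring order: rings A, B and the galloyl ring are bought intact; ring C is the only ring formed, in the annulation.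

Key step: step 8

Assumption: the facial sense induced by a given antipode of the chiral Brønsted acid on this new dienophile cannot be predicted with confidence, so the antipode that delivers the (2R,3S) product is chosen after a small screen (both antipodes are accessible); commercial 3,4,5-tris(benzyloxy)benzoic acid replaces benzylation of gallic acid.

**Route**

Step 1
Reactants: 1 3,4,5-trihydroxybenzaldehyde (dried)
Product: 2 7-hydroxy-2,2-diphenyl-1,3-benzodioxole-5-carbaldehyde
Conditions: Ph2CCl2 (1.2 equiv), Ph2O, 175 °C, 45 min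
Reagents that add atoms: dichlorodiphenylmethane ClC(Cl)(c1ccccc1)c1ccccc1
Why: Double O-alkylation by the gem-dichloride (ketalisation) can only bridge two adjacent phenols, so one vicinal pair is tied up as the 2,2-diphenyl-1,3-benzodioxole and one meta OH stays free, the two possible pairs being equivalent by symmetry.

Step 2
Reactants: 2 7-hydroxy-2,2-diphenyl-1,3-benzodioxole-5-carbaldehyde
Product: 3 7-(allyloxy)-2,2-diphenyl-1,3-benzodioxole-5-carbaldehyde
Conditions: allyl bromide, K2CO3, DMF, rt
Reagents that add atoms: allyl bromide C=CCBr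
Why: Williamson etherification of the only free phenol, with aldehyde and ketal inert to K2CO3.

Step 3
Reactants: 3 7-(allyloxy)-2,2-diphenyl-1,3-benzodioxole-5-carbaldehyde; 4 bis(pinacolato)borylmethane
Product: 5 (E)-2-[7-(allyloxy)-2,2-diphenyl-1,3-benzodioxol-5-yl]ethenylboronic acid pinacol ester
Conditions: LiTMP (lithium 2,2,6,6-tetramethylpiperidide), 4, THF, 0 °C; then 3, −78 °C → rt
Reagents that add atoms: none
Why: Boron-Wittig olefination, in which the α-boryl carbanion adds to the aldehyde and syn-elimination of the boron oxide gives the 1,2-disubstituted alkenylboronate, for which high E selectivity is the established outcome with this reagent.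

Step 4
Reactants: 5 (E)-alkenylboronic acid pinacol ester
Product: 6 potassium (E)-{2-[7-(allyloxy)-2,2-diphenyl-1,3-benzodioxol-5-yl]ethenyl}trifluoroborate
Conditions: KHF2 (aq.), MeOH, rt
Reagents that add atoms: potassium hydrogen difluoride F.[F-].[K+]
Why: Standard fluoride exchange of a pinacol boronate to the crystalline, more readily transmetalating trifluoroborate salt, with retention of alkene geometry.

Step 5
Reactants: 6 potassium (E)-alkenyltrifluoroborate; 7 pivalic acid
Product: 8 (E)-2-[7-(allyloxy)-2,2-diphenyl-1,3-benzodioxol-5-yl]ethenyl pivalate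
Conditions: CuBr (10 mol%), DMAP (20 mol%), 4 Å MS, O2 (1 atm), DCM/DMSO, 40 °C
Reagents that add atoms: none
Why: Copper-catalysed oxidative C–O coupling (Chan–Lam type) of an alkenyltrifluoroborate with a carboxylic acid is a known enol-ester synthesis that proceeds through transmetalation and reductive elimination with retention of the E geometry, the allyl ether and ketal being spectators.

Step 6
Reactants: 9 2,4,6-trihydroxybenzaldehyde
Product: 10 2,4-bis(benzyloxy)-6-hydroxybenzaldehyde
Conditions: BnBr (2.05 equiv), K2CO3, DMF, 0 °C → rt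
Reagents that add atoms: benzyl bromide BrCc1ccccc1
Why: Williamson benzylation takes the 4-OH and one ortho OH, while the last ortho OH is locked in a hydrogen bond to the formyl group and is much less nucleophilic, so alkylation should stop at the dibenzyl ether.

Step 7
Reactants: 10 2,4-bis(benzyloxy)-6-hydroxybenzaldehyde
Product: 11 3,5-bis(benzyloxy)-2-(hydroxymethyl)phenol
Conditions: NaBH4, THF/MeOH, 0 °C, 15 min; pH 7 buffer work-up; prepared immediately before step 8
Reagents that add atoms: none
Why: NaBH4 reduction of the aryl aldehyde to the benzylic alcohol leaves benzyl ethers untouched, and the cold, buffered work-up avoids premature ionisation of the electron-rich salicyl alcohol.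

Step 8
Reactants: 11 3,5-bis(benzyloxy)-2-(hydroxymethyl)phenol; 8 (E)-enol pivalate
Product: 13 (2R,3S)-2-[7-(allyloxy)-2,2-diphenyl-1,3-benzodioxol-5-yl]-5,7-bis(benzyloxy)chroman-3-yl pivalate, via o-quinone methide 12 (not isolated)
Conditions: 8 (1.5 equiv), 3,3'-bis(2,4,6-triisopropylphenyl)-1,1'-binaphthyl-2,2'-diyl N-triflylphosphoramide (10 mol%, antipode per the assumption), 4 Å MS, toluene/DCM, −20 °C; 11 added by syringe pump over several hours
Reagents that add atoms: none
Why: Proposed new method: the chiral acid ionises the benzylic C–OH of 11, assisted by the ortho and para benzyloxy groups, to the hydrogen-bonded o-quinone methide 12, whose CH2 terminus is attacked by the pivaloyloxy-bearing alkene carbon of 8 (C3–C4) while the methide oxygen captures the developing alkoxybenzylic cation (O1–C2) in a concerted but asynchronous inverse-electron-demand oxa-[4+2]; the closest known reaction is the chiral phosphoramide-catalysed cycloaddition of in situ o-quinone methides with styrenes, extended here to a β-acyloxystyrene and a methide that is unsubstituted at carbon. Ring C closes by intermolecular [4+2] annulation, which in a stepwise limit would be a 6-endo capture of the C2 cation by the phenolic oxygen. The 2,3-trans relationship is transferred from the (E)-alkene by suprafacial addition, and a stepwise path should converge on the same trans isomer through pivalate participation at C2; the absolute configuration (2R,3S) is imposed by the chiral counter-anion bound to the protonated methide, which differentiates the two alkene faces. The step needs aryl at C2 and oxygen at C3, which is secured because the para oxygen of the dioxole, held coplanar with ring B, stabilises positive charge at C2 far better than the weakly donating pivaloyloxy group could at C3. It also needs 12 to be trapped by 8 faster than it alkylates ring A of 11 or 13, which is addressed by slow addition of 11 to an excess of 8.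

Step 9
Reactants: 13 (2R,3S)-flavan-3-yl pivalate
Product: 14 (2R,3S)-2-[7-(allyloxy)-2,2-diphenyl-1,3-benzodioxol-5-yl]-5,7-bis(benzyloxy)chroman-3-ol
Conditions: LiAlH4, THF, 0 °C; H2O, 15% NaOH, H2O
Reagents that add atoms: none
Why: Hydride reduction cleaves the hindered secondary pivalate to the alkoxide and neopentyl alcohol without touching benzyl or allyl ethers or the ketal, and neither stereocentre is labile under these conditions.

Step 10
Reactants: 14 (2R,3S)-3'-O-allyl flavan-3-ol
Product: 15 (2R,3S)-5,7-bis(benzyloxy)-2-(7-hydroxy-2,2-diphenyl-1,3-benzodioxol-5-yl)chroman-3-ol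
Conditions: Pd(PPh3)4 (5 mol%), morpholine, THF, rt
Reagents that add atoms: none
Why: Tsuji–Trost deallylation, in which zerovalent palladium ionises the aryl allyl ether to a π-allyl complex and the phenoxide and morpholine captures the allyl group, leaving benzyl ethers, ketal and the 3-OH untouched.

Step 11
Reactants: 16 3,4,5-tris(benzyloxy)benzoic acid
Product: 17 3,4,5-tris(benzyloxy)benzoyl chloride
Conditions: (COCl)2, DMF (cat.), DCM, 0 °C → rt; concentrated and used crude
Reagents that add atoms: oxalyl chloride ClC(=O)C(=O)Cl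
Why: Acid chloride formation through the Vilsmeier-type chloroiminium species, which benzyl aryl ethers tolerate.

Step 12
Reactants: 15 (2R,3S)-3'-phenol flavan-3-ol; 17 3,4,5-tris(benzyloxy)benzoyl chloride
Product: 18 5-[(2R,3S)-5,7-bis(benzyloxy)-3-hydroxychroman-2-yl]-2,2-diphenyl-1,3-benzodioxol-4-yl 3,4,5-tris(benzyloxy)benzoate
Conditions: 17 (1.05 equiv), Et3N, DCM, −20 → 0 °C (no DMAP)
Reagents that add atoms: none
Why: Chemoselective Einhorn-type O-acylation, since under amine base without a nucleophilic catalyst the phenol (as its hydrogen-bonded phenoxide) should react with the aroyl chloride far faster than the hindered secondary 3-OH.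

Step 13
Reactants: 18 protected 3'-O-galloyl gallocatechin
Product: 19 gallocatechin 3'-O-gallate, (2R,3S)
Conditions: H2 (1 atm), Pd(OH)2/C, THF/MeOH, rt; filtration and evaporation without base
Reagents that add atoms: none
Why: Catalytic hydrogenolysis cleaves the five O-benzyl groups and the benzhydryl-type ketal (as diphenylmethane) while the aryl ester and the flavan C2–O bond should survive, and the base-free work-up is chosen to suppress galloyl migration to O4'.

**Compound list**

1 | 3,4,5-trihydroxybenzaldehyde | O=Cc1cc(O)c(O)c(O)c1 | starting material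
2 | 7-hydroxy-2,2-diphenyl-1,3-benzodioxole-5-carbaldehyde | O=Cc1cc(O)c2OC(c3ccccc3)(c3ccccc3)Oc2c1 | intermediate
3 | 7-(allyloxy)-2,2-diphenyl-1,3-benzodioxole-5-carbaldehyde | C=CCOc1cc(C=O)cc2OC(c3ccccc3)(c3ccccc3)Oc12 | intermediate
4 | bis(pinacolato)borylmethane | CC1(C)OB(CB2OC(C)(C)C(C)(C)O2)OC1(C)C | starting material
5 | (E)-2-[7-(allyloxy)-2,2-diphenyl-1,3-benzodioxol-5-yl]ethenylboronic acid pinacol ester | C=CCOc1cc(/C=C/B2OC(C)(C)C(C)(C)O2)cc2OC(c3ccccc3)(c3ccccc3)Oc12 | intermediate
6 | potassium (E)-{2-[7-(allyloxy)-2,2-diphenyl-1,3-benzodioxol-5-yl]ethenyl}trifluoroborate | C=CCOc1cc(/C=C/[B-](F)(F)F)cc2OC(c3ccccc3)(c3ccccc3)Oc12.[K+] | intermediate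
7 | pivalic acid | CC(C)(C)C(=O)O | starting material
8 | (E)-2-[7-(allyloxy)-2,2-diphenyl-1,3-benzodioxol-5-yl]ethenyl pivalate | C=CCOc1cc(/C=C/OC(=O)C(C)(C)C)cc2OC(c3ccccc3)(c3ccccc3)Oc12 | intermediate
9 | 2,4,6-trihydroxybenzaldehyde | O=Cc1c(O)cc(O)cc1O | starting material
10 | 2,4-bis(benzyloxy)-6-hydroxybenzaldehyde | O=Cc1c(O)cc(OCc2ccccc2)cc1OCc1ccccc1 | intermediate
11 | 3,5-bis(benzyloxy)-2-(hydroxymethyl)phenol | OCc1c(O)cc(OCc2ccccc2)cc1OCc1ccccc1 | intermediate
12 | 3,5-bis(benzyloxy)-6-methylidenecyclohexa-2,4-dien-1-one (o-quinone methide) | C=C1C(=O)C=C(OCc2ccccc2)C=C1OCc1ccccc1 | intermediate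
13 | (2R,3S)-2-[7-(allyloxy)-2,2-diphenyl-1,3-benzodioxol-5-yl]-5,7-bis(benzyloxy)chroman-3-yl pivalate | C=CCOc1cc([C@H]2Oc3cc(OCc4ccccc4)cc(OCc4ccccc4)c3C[C@@H]2OC(=O)C(C)(C)C)cc2OC(c3ccccc3)(c3ccccc3)Oc12 | intermediate
14 | (2R,3S)-2-[7-(allyloxy)-2,2-diphenyl-1,3-benzodioxol-5-yl]-5,7-bis(benzyloxy)chroman-3-ol | C=CCOc1cc([C@H]2Oc3cc(OCc4ccccc4)cc(OCc4ccccc4)c3C[C@@H]2O)cc2OC(c3ccccc3)(c3ccccc3)Oc12 | intermediate
15 | (2R,3S)-5,7-bis(benzyloxy)-2-(7-hydroxy-2,2-diphenyl-1,3-benzodioxol-5-yl)chroman-3-ol | Oc1cc([C@H]2Oc3cc(OCc4ccccc4)cc(OCc4ccccc4)c3C[C@@H]2O)cc2OC(c3ccccc3)(c3ccccc3)Oc12 | intermediate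
16 | 3,4,5-tris(benzyloxy)benzoic acid | OC(=O)c1cc(OCc2ccccc2)c(OCc2ccccc2)c(OCc2ccccc2)c1 | starting material
17 | 3,4,5-tris(benzyloxy)benzoyl chloride | O=C(Cl)c1cc(OCc2ccccc2)c(OCc2ccccc2)c(OCc2ccccc2)c1 | intermediate
18 | 5-[(2R,3S)-5,7-bis(benzyloxy)-3-hydroxychroman-2-yl]-2,2-diphenyl-1,3-benzodioxol-4-yl 3,4,5-tris(benzyloxy)benzoate | O=C(Oc1cc([C@H]2Oc3cc(OCc4ccccc4)cc(OCc4ccccc4)c3C[C@@H]2O)cc2OC(c3ccccc3)(c3ccccc3)Oc12)c1cc(OCc2ccccc2)c(OCc2ccccc2)c(OCc2ccccc2)c1 | intermediate
19 | gallocatechin 3'-O-gallate, (2R,3S) | O=C(Oc1cc([C@H]2Oc3cc(O)cc(O)c3C[C@@H]2O)cc(O)c1O)c1cc(O)c(O)c(O)c1 | target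

**Step count**

Total: 13 steps. Longest linear sequence: 10 steps (steps 1, 2, 3, 4, 5, 8, 9, 10, 12, 13, from 3,4,5-trihydroxybenzaldehyde).

**Steps most likely to fail**

Step 8 (bears the label "Proposed new method:"). Several processes may defeat it:
- alkylation of the electron-rich ring A of 11 or 13 by the quinone methide, outrunning the cycloaddition;
- reversed regiochemistry, if the acyloxy group rather than the aryl group directs, leading to an acylal;
- acid-mediated hydrolysis, transacylation or oligomerisation of the enol ester, or loss of the ketal;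
- weak facial discrimination, because the dienophile offers no hydrogen-bond donor to the catalyst.

The fallback uses known chemistry only; it sets out from aldehyde 3 and returns at alcohol 14. Claisen–Schmidt condensation of 3 with commercial 1-[2,4-bis(benzyloxy)-6-hydroxyphenyl]ethanone (KOH, EtOH/THF) should give the (E)-2'-hydroxychalcone F1. O-Ethoxycarbonylation (ClCO2Et, Et3N, THF, 0 °C) gives the aryl ethyl carbonate F2, which is reduced in the same flask with NaBH4/H2O to the (E)-2-cinnamylphenol F3 by reductive deoxygenation through the vinylogous quinone methide. Silylation (TIPSCl, imidazole, DMF) gives the silyl ether F4. Shi epoxidation with the L-fructose-type (enantiomeric) ketone, KHSO5 (as Oxone), K2CO3 buffer, MeCN/dimethoxymethane, 0 °C, should give the (2S,3S)-trans-epoxide F5; the terminal allyl alkene is a poor substrate for this catalyst and should survive. Buffered desilylation (TBAF/AcOH, THF, 0 °C) gives the epoxy phenol F6. Catalytic camphorsulfonic acid in DCM then opens the epoxide 6-endo at the benzylic carbon with inversion, giving 14 with the (2R,3S) configuration.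

Step 5. Protodeboronation, oxidative homocoupling to the diene, or erosion of alkene geometry may compete with C–O bond formation. The fallback sets out from boronate 5 and returns at 8. Oxidation of 5 (NaBO3·4H2O, THF/H2O) gives the arylacetaldehyde F7. O-Acylation of its enol (pivalic anhydride, Et3N, DMAP cat., DCM) gives 8 together with the (Z)-enol pivalate F8. The isomers are separated by chromatography, and F8 is recycled by thiyl-radical equilibration (PhSSPh, light) toward the more stable E isomer.

Step 12. Chemoselectivity may be lost, with acylation of the secondary 3-OH or diacylation. The fallback sets out from 14 and returns at the target 19. The 3-OH is benzylated first (NaH, BnBr, DMF) to the 3-O-benzyl ether F9. Deallylation as in step 10 gives the phenol F10, now the only hydroxyl. Acylation with 17 (Et3N, DMAP, DCM) gives the ester F11. Hydrogenolysis as in step 13 removes the additional benzyl ether together with the others and gives 19.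

**Further compounds**

F1 | step 8 | (E)-3-[7-(allyloxy)-2,2-diphenyl-1,3-benzodioxol-5-yl]-1-[2,4-bis(benzyloxy)-6-hydroxyphenyl]prop-2-en-1-one | O=C(/C=C/c1cc(OCC=C)c2OC(c3ccccc3)(c3ccccc3)Oc2c1)c1c(O)cc(OCc2ccccc2)cc1OCc1ccccc1
F2 | step 8 | 2-{(E)-3-[7-(allyloxy)-2,2-diphenyl-1,3-benzodioxol-5-yl]prop-2-enoyl}-3,5-bis(benzyloxy)phenyl ethyl carbonate | CCOC(=O)Oc1cc(OCc2ccccc2)cc(OCc2ccccc2)c1C(=O)/C=C/c1cc(OCC=C)c2OC(c3ccccc3)(c3ccccc3)Oc2c1
F3 | step 8 | 2-{(E)-3-[7-(allyloxy)-2,2-diphenyl-1,3-benzodioxol-5-yl]prop-2-en-1-yl}-3,5-bis(benzyloxy)phenol | Oc1cc(OCc2ccccc2)cc(OCc2ccccc2)c1C/C=C/c1cc(OCC=C)c2OC(c3ccccc3)(c3ccccc3)Oc2c1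
F4 | step 8 | triisopropylsilyl ether of F3 | CC(C)[Si](C(C)C)(C(C)C)Oc1cc(OCc2ccccc2)cc(OCc2ccccc2)c1C/C=C/c1cc(OCC=C)c2OC(c3ccccc3)(c3ccccc3)Oc2c1
F5 | step 8 | (2S,3S)-2-[7-(allyloxy)-2,2-diphenyl-1,3-benzodioxol-5-yl]-3-[2,4-bis(benzyloxy)-6-(triisopropylsilyloxy)benzyl]oxirane | CC(C)[Si](C(C)C)(C(C)C)Oc1cc(OCc2ccccc2)cc(OCc2ccccc2)c1C[C@@H]1O[C@H]1c1cc(OCC=C)c2OC(c3ccccc3)(c3ccccc3)Oc2c1
F6 | step 8 | 2-{[(2S,3S)-3-(7-(allyloxy)-2,2-diphenyl-1,3-benzodioxol-5-yl)oxiran-2-yl]methyl}-3,5-bis(benzyloxy)phenol | Oc1cc(OCc2ccccc2)cc(OCc2ccccc2)c1C[C@@H]1O[C@H]1c1cc(OCC=C)c2OC(c3ccccc3)(c3ccccc3)Oc2c1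
F7 | step 5 | 2-[7-(allyloxy)-2,2-diphenyl-1,3-benzodioxol-5-yl]acetaldehyde | O=CCc1cc(OCC=C)c2OC(c3ccccc3)(c3ccccc3)Oc2c1
F8 | step 5 | (Z)-2-[7-(allyloxy)-2,2-diphenyl-1,3-benzodioxol-5-yl]ethenyl pivalate | C=CCOc1cc(/C=C\OC(=O)C(C)(C)C)cc2OC(c3ccccc3)(c3ccccc3)Oc12
F9 | step 12 | (2R,3S)-2-[7-(allyloxy)-2,2-diphenyl-1,3-benzodioxol-5-yl]-3,5,7-tris(benzyloxy)chroman | C=CCOc1cc([C@H]2Oc3cc(OCc4ccccc4)cc(OCc4ccccc4)c3C[C@@H]2OCc2ccccc2)cc2OC(c3ccccc3)(c3ccccc3)Oc12
F10 | step 12 | 2,2-diphenyl-6-[(2R,3S)-3,5,7-tris(benzyloxy)chroman-2-yl]-1,3-benzodioxol-4-ol | Oc1cc([C@H]2Oc3cc(OCc4ccccc4)cc(OCc4ccccc4)c3C[C@@H]2OCc2ccccc2)cc2OC(c3ccccc3)(c3ccccc3)Oc12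
F11 | step 12 | 2,2-diphenyl-6-[(2R,3S)-3,5,7-tris(benzyloxy)chroman-2-yl]-1,3-benzodioxol-4-yl 3,4,5-tris(benzyloxy)benzoate | O=C(Oc1cc([C@H]2Oc3cc(OCc4ccccc4)cc(OCc4ccccc4)c3C[C@@H]2OCc2ccccc2)cc2OC(c3ccccc3)(c3ccccc3)Oc12)c1cc(OCc2ccccc2)c(OCc2ccccc2)c(OCc2ccccc2)c1
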